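**Plan**

1. Retrosynthesis: cut C12–C13 (sp3–sp2 coupling to purchased 4-bromobutenolide) and C11=C12 (methylenation). Take the cis H-5/HO-6 pair back to a C5=C6 alkene. Then cut C7–C8 and C9–C10 together ([4+2] retron), which opens ring B to a ring-A vinyl diene and a 2-butynoate.
2. Enabling feature: ring B holds C8=C9 in a 1,4 relation to the latent C5=C6 bond across quaternary C10 and C7, so it is an alkyne–diene cycloadduct. O-2 on ring A is 1,3-cis to the C10–C9 bond, so C11 can be carried as the carbonyl of a 2α-O ester tether (a temporary six-membered lactone).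
3. Forward: ketoisophorone supplies all nine ring-A carbons (C1–C5, C10, C18–C20); C–H acetoxylation makes C19; triflate/Stille adds C6–C7; a Mitsunobu step adds C8, C9, C11, C17. The Diels–Alder step then closes ring B, the last ring to be closed (the butenolide ring is bought), followed by tether reduction, hydroboration, oxidation, methylenation and coupling.
4. Stereochemistry: C2 from asymmetric transfer hydrogenation (inverted once, in the Mitsunobu step); C4 from the equatorial-methyl preference of the oxime palladacycle; C10 from the tether; C5 and C6 from α-face syn-hydroboration.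

Key step: step 11

Remark: labdane numbering is used for every intermediate (C2 carbinol carbon, C4 quaternary carbon, C5 and C10 the future ring-fusion carbons, C19 the 4β-carbon); β is the ring face that carries C19 and, in the target, the C10 methyl.

**Route**

Step 1
Reactants: 1 ketoisophorone
Product: 2 (R)-4-hydroxy-2,6,6-trimethylcyclohex-2-en-1-one
Conditions: RuCl(p-cymene)[(R,R)-TsDPEN] (1 mol %), iPrOH, rt
Reagents that add atoms: none
Why: Asymmetric transfer hydrogenation (metal–ligand bifunctional hydride delivery) should reduce only the unhindered enone carbonyl, and the catalyst antipode is chosen to set the carbinol (labdane C2) as R on the usual model in which the enone π-system takes the place of an aryl group.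

Step 2
Reactants: 2 (R)-4-hydroxy-2,6,6-trimethylcyclohex-2-en-1-one
Product: 4 (4S,6R)-4-hydroxy-2,2,6-trimethylcyclohexan-1-one, via trans epimer 3 (not isolated)
Conditions: H2 (1 atm), Pd/C, EtOAc, rt; then NaOMe (cat.), MeOH, rt
Reagents that add atoms: none
Why: Heterogeneous hydrogenation saturates the enone C=C, and methoxide equilibration through the only available enolate should move the C10 epimer mixture to the all-equatorial cis isomer, which fixes the chair needed in step 4.

Step 3
Reactants: 4 (4S,6R)-4-hydroxy-2,2,6-trimethylcyclohexan-1-one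
Product: 6 O-acetyl oxime acetate of 4, via hydroxy oxime 5 (not isolated)
Conditions: NH2OH·HCl, NaOAc, EtOH/H2O, 80 °C; then Ac2O, pyridine, DMAP (cat.), CH2Cl2, rt
Reagents that add atoms: hydroxylamine hydrochloride NO.Cl; acetic anhydride CC(=O)OC(C)=O
Why: Oxime condensation followed by O-acetylation gives the O-acetyl oxime directing group with its oxygen anti to the quaternary carbon, and the same acetylation protects the C2 hydroxyl.

Step 4
Reactants: 6 O-acetyl oxime acetate
Product: 7 19-acetoxy O-acetyl oxime acetate (CH2OAc cis to the ring acetate)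
Conditions: Pd(OAc)2 (5 mol %), PhI(OAc)2 (1.5 equiv), AcOH/Ac2O 1:1, 100 °C
Reagents that add atoms: (diacetoxyiodo)benzene CC(=O)OI(OC(C)=O)c1ccccc1
Why: Oxime-directed palladium-catalysed C(sp3)–H acetoxylation proceeds through a five-membered palladacycle that only the methyl lying in the C=N plane (the equatorial 4β-methyl, cis to the equatorial C2 acetate in the locked chair) can form, and oxidation of divalent to tetravalent palladium by PhI(OAc)2 with C–O reductive elimination then sets C4.

Step 5
Reactants: 7 19-acetoxy O-acetyl oxime acetate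
Product: 9 (2R,4S,6R)-4-hydroxy-2-(hydroxymethyl)-2,6-dimethylcyclohexan-1-one, via oxime diol 8 (not isolated)
Conditions: K2CO3 (cat.), MeOH, rt; then NaHSO3, EtOH/H2O, 80 °C
Reagents that add atoms: water O
Why: Transesterification removes the three acetyl groups and bisulfite-mediated hydrolytic deoximation returns the ketone under non-basic conditions that should spare the retro-aldol-prone β-hydroxy ketone.

Step 6
Reactants: 9 keto diol
Product: 11 2β-OTES 19-OTBDPS ketone, via mono-TBDPS ether 10 (not isolated)
Conditions: TBDPSCl (1.05 equiv), imidazole, DMF, 0 °C; then TESCl, rt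
Reagents that add atoms: tert-butyl(chloro)diphenylsilane CC(C)(C)[Si](Cl)(c1ccccc1)c1ccccc1; chlorotriethylsilane CC[Si](Cl)(CC)CC
Why: Silyl ether formation is chemoselective by size, the bulky TBDPS chloride taking the primary hydroxyl before TESCl caps the secondary one, which gives two silyl ethers of different acid lability.

Step 7
Reactants: 11 2β-OTES 19-OTBDPS ketone
Product: 13 C5 enol triflate (C5=C10), via potassium enolate 12 (not isolated)
Conditions: KN(SiMe3)2, THF, −78 °C; then PhNTf2, −78 → 0 °C
Reagents that add atoms: N-phenylbis(trifluoromethanesulfonimide) O=S(=O)(N(c1ccccc1)S(=O)(=O)C(F)(F)F)C(F)(F)F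
Why: Enolisation can occur only toward C10 because C4 is quaternary, so O-triflation of the potassium enolate should give a single tetrasubstituted enol triflate and removes the auxiliary C10 stereocentre.

Step 8
Reactants: 13 C5 enol triflate
Product: 14 bis-silyl vinyl diene (C10=C5–C6=C7)
Conditions: CH2=CHSnBu3, Pd(PPh3)4 (5 mol %), LiCl, THF, 70 °C
Reagents that add atoms: tributyl(vinyl)stannane C=C[Sn](CCCC)(CCCC)CCCC
Why: Stille cross-coupling of a hindered cyclohexenyl triflate with a vinylstannane (LiCl-assisted, zerovalent palladium) is the established way to 1-vinyl-2,6,6-trisubstituted cyclohexenes and creates no stereocentre.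

Step 9
Reactants: 14 bis-silyl vinyl diene
Product: 15 2β-dienol (19-OTBDPS)
Conditions: PPTS (cat.), MeOH/CH2Cl2, rt
Reagents that add atoms: none
Why: Acid-catalysed methanolysis cleaves the secondary TES ether far faster than the primary TBDPS ether and should leave the diene untouched.

Step 10
Reactants: 15 2β-dienol; 16 2-butynoic acid
Product: 17 2α-(2-butynoyloxy) diene
Conditions: PPh3, DIAD, THF, 0 °C → rt (acid added last)
Reagents that add atoms: none
Why: Mitsunobu esterification displaces the activated C2 oxygen by 2-butynoate with inversion (SN2), which both sets the 2α-configuration of the target and places the dienophile on the α-face, trans to C19.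

Step 11
Reactants: 17 2α-(2-butynoyloxy) diene
Product: 18 tricyclic lactone (ring B as 5,8-diene; C11 carbonyl bridged to O-2)
Conditions: PhMe (5 mM), BHT (cat.), 170 °C, sealed tube
Reagents that add atoms: none
Why: The step is a thermal, concerted but asynchronous [4+2] cycloaddition (type 1 intramolecular Diels–Alder) of the 2-alkynoate onto the semicyclic C10=C5–C6=C7 diene, C8 bonding to C7 and C9 to C10, and it gives a 1,4-cyclohexadiene because the dienophile is an alkyne. The closest known reaction type is the intramolecular Diels–Alder reaction of 2-alkynoate esters of hydroxylated 1-vinyl-2,6,6-trisubstituted cyclohexenes, which gives lactone-annulated decalin dienes of the labdane family. Ring B closes as the six-membered cycloadduct ring (new σ-bonds C7–C8 and C9–C10), and the temporary six-membered lactone (C10, C1, C2, O, C11, C9) closes in the same event as the tether ring, forming a 2-oxabicyclo[3.3.1]nonane with ring A. The one new stereocentre, quaternary C10, is controlled by C2: the ester oxygen is on the α-face and the four-atom tether can reach only the α-face of C10, so C9 enters α and the C10 methyl is left β, cis to C19. The step needs regioselectivity (C17-bearing carbon to C7, carbonyl-bearing carbon to C10), which the tether length enforces and the polarity of the ynoate reinforces, and it needs to outrun a [1,5]-hydrogen shift of the Z-methyl diene, which high dilution at the lowest effective temperature is meant to secure.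

Step 12
Reactants: 18 tricyclic lactone
Product: 19 2α,11-diol 5,8-diene (19-OTBDPS)
Conditions: iBu2AlH (4 equiv), CH2Cl2, −78 → 0 °C; aq. KNaC4H4O6 work-up
Reagents that add atoms: none
Why: 1,2-Reduction of the unsaturated lactone by the aluminium hydride cuts the tether to the 2α-hydroxyl and the C11 allylic alcohol, which lets ring A relax to the chair with C19 and the C10 methyl axial on the β-face.

Step 13
Reactants: 19 2α,11-diol 5,8-diene
Product: 21 2α,6α,11-triol 8-ene (19-OTBDPS), via C6 alkylborane 20 (not isolated)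
Conditions: BH3·THF (5 equiv), THF, 0 °C → rt; then NaOH, H2O2, 0 °C → rt
Reagents that add atoms: hydrogen peroxide OO
Why: Hydroboration–oxidation adds H and B syn and anti-Markovnikov across the trisubstituted C5=C6 bond from the α-face, opposite the two β-axial groups at C4 and C10, so C5–H and C6–OH should both become α, while the tetrasubstituted C8=C9 bond is too hindered to react.

Step 14
Reactants: 21 2α,6α,11-triol 8-ene
Product: 22 C11 enal (2α,6α-diol; 19-OTBDPS)
Conditions: MnO2 (20 equiv), CH2Cl2, rt
Reagents that add atoms: none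
Why: MnO2 oxidation is selective for the allylic primary alcohol and should leave the two saturated secondary alcohols alone.

Step 15
Reactants: 22 C11 enal
Product: 23 8,11-diene 2α,6α-diol (19-OTBDPS)
Conditions: Ph3PCH3Br, KOtBu (4 equiv each), THF, 0 °C → rt
Reagents that add atoms: methyltriphenylphosphonium bromide C[P+](c1ccccc1)(c1ccccc1)c1ccccc1.[Br-]
Why: Wittig methylenation of the hindered enal with the small non-stabilised ylide adds C12 and tolerates the free hydroxyls when the ylide is used in excess.

Step 16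
Reactants: 23 8,11-diene 2α,6α-diol; 24 4-bromofuran-2(5H)-one
Product: 26 19-O-TBDPS ether of the target, via B-alkyl-9-BBN adduct 25 (not isolated)
Conditions: 9-BBN dimer (excess), THF, 0 °C → rt; then 24, Pd(dppf)Cl2 (10 mol %), AsPh3, K3PO4 (aq), DMF, rt
Reagents that add atoms: none
Why: 9-BBN hydroborates only the monosubstituted terminus of the diene to put boron on C12, and B-alkyl Suzuki–Miyaura coupling with the β-bromobutenolide then forms the C12–C13 bond without touching a stereocentre.

Step 17
Reactants: 26 19-O-TBDPS ether of the target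
Product: 27 2α,6α,19-trihydroxylabda-8,13-dien-15,16-olide (target)
Conditions: HF·pyridine, THF/pyridine, 0 °C → rt
Reagents that add atoms: none
Why: Fluoride-mediated desilylation under buffered, weakly acidic conditions frees the C19 hydroxyl without opening or isomerising the butenolide.

**Compound list**

1 | ketoisophorone (2,6,6-trimethylcyclohex-2-ene-1,4-dione) | CC1=CC(=O)CC(C)(C)C1=O | starting material
2 | (R)-4-hydroxy-2,6,6-trimethylcyclohex-2-en-1-one | CC1=C[C@H](O)CC(C)(C)C1=O | intermediate
3 | (4S,6S)-4-hydroxy-2,2,6-trimethylcyclohexan-1-one (trans epimer, formed and equilibrated in the flask) | O=C1[C@@H](C)C[C@H](O)CC1(C)C | intermediate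
4 | (4S,6R)-4-hydroxy-2,2,6-trimethylcyclohexan-1-one (cis, all-equatorial) | O=C1[C@H](C)C[C@H](O)CC1(C)C | intermediate
5 | oxime of 4 (oxime oxygen syn to the CHMe carbon) | O/N=C1\[C@H](C)C[C@H](O)CC1(C)C | intermediate
6 | (4S,6R)-4-acetoxy-2,2,6-trimethylcyclohexan-1-one O-acetyl oxime | CC(=O)O/N=C1\[C@H](C)C[C@H](OC(C)=O)CC1(C)C | intermediate
7 | 19-acetoxy derivative of 6 (2β-OAc, 4β-CH2OAc, 4α-Me, 10β-Me; O-acetyl oxime at C5) | CC(=O)O/N=C1\[C@H](C)C[C@H](OC(C)=O)C[C@]1(C)COC(C)=O | intermediate
8 | oxime diol (2β-OH, 4β-CH2OH, oxime at C5) | O/N=C1\[C@H](C)C[C@H](O)C[C@]1(C)CO | intermediate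
9 | (2R,4S,6R)-4-hydroxy-2-(hydroxymethyl)-2,6-dimethylcyclohexan-1-one (CH2OH cis to OH and to the C6 methyl) | O=C1[C@H](C)C[C@H](O)C[C@]1(C)CO | intermediate
10 | mono-TBDPS ether of 9 (19-OTBDPS, 2β-OH) | O=C1[C@H](C)C[C@H](O)C[C@]1(C)CO[Si](c1ccccc1)(c1ccccc1)C(C)(C)C | intermediate
11 | ketone with 2β-OTES, 4β-CH2OTBDPS, 4α-Me, 10β-Me | O=C1[C@H](C)C[C@H](O[Si](CC)(CC)CC)C[C@]1(C)CO[Si](c1ccccc1)(c1ccccc1)C(C)(C)C | intermediate
12 | potassium C5(O)=C10 enolate of 11 | [K+].[O-]C1=C(C)C[C@H](O[Si](CC)(CC)CC)C[C@]1(C)CO[Si](c1ccccc1)(c1ccccc1)C(C)(C)C | intermediate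
13 | enol triflate (C5-OTf, C5=C10; 2β-OTES, 4β-CH2OTBDPS) | O=S(=O)(OC1=C(C)C[C@H](O[Si](CC)(CC)CC)C[C@]1(C)CO[Si](c1ccccc1)(c1ccccc1)C(C)(C)C)C(F)(F)F | intermediate
14 | vinyl diene (C10=C5–C6=C7; 2β-OTES, 4β-CH2OTBDPS) | C=CC1=C(C)C[C@H](O[Si](CC)(CC)CC)C[C@]1(C)CO[Si](c1ccccc1)(c1ccccc1)C(C)(C)C | intermediate
15 | dienol (2β-OH, 4β-CH2OTBDPS) | C=CC1=C(C)C[C@H](O)C[C@]1(C)CO[Si](c1ccccc1)(c1ccccc1)C(C)(C)C | intermediate
16 | 2-butynoic acid | CC#CC(=O)O | starting material
17 | diene 2-butynoate (2α-ester, 4β-CH2OTBDPS, trans to each other) | C=CC1=C(C)C[C@@H](OC(=O)C#CC)C[C@]1(C)CO[Si](c1ccccc1)(c1ccccc1)C(C)(C)C | intermediate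
18 | tricyclic lactone: ring-B 5,8-diene, 10β-Me, C9–C11(=O)–O–C2α bridge, 4β-CH2OTBDPS | CC1=C2C(=O)O[C@@H]3C[C@@]2(C)C(=CC1)[C@@](C)(CO[Si](c4ccccc4)(c4ccccc4)C(C)(C)C)C3 | intermediate
19 | diol: 2α-OH, C9–CH2OH (C11), 5,8-diene, 10β-Me, 4β-CH2OTBDPS | CC1=C(CO)[C@@]2(C)C[C@@H](O)C[C@](C)(CO[Si](c3ccccc3)(c3ccccc3)C(C)(C)C)C2=CC1 | intermediate
20 | C6α alkylborane with 5α-H (drawn as the monoalkylborane with hydroxyls free; in the flask these are borate esters) | CC1=C(CO)[C@@]2(C)C[C@@H](O)C[C@](C)(CO[Si](c3ccccc3)(c3ccccc3)C(C)(C)C)[C@@H]2[C@@H](B)C1 | intermediate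
21 | triol: 2α-OH, 6α-OH, C11–OH, 5α-H, 8-ene, 4β-CH2OTBDPS | CC1=C(CO)[C@@]2(C)C[C@@H](O)C[C@](C)(CO[Si](c3ccccc3)(c3ccccc3)C(C)(C)C)[C@@H]2[C@@H](O)C1 | intermediate
22 | enal: C9–CHO (C11), 2α,6α-diol, 8-ene, 4β-CH2OTBDPS | CC1=C(C=O)[C@@]2(C)C[C@@H](O)C[C@](C)(CO[Si](c3ccccc3)(c3ccccc3)C(C)(C)C)[C@@H]2[C@@H](O)C1 | intermediate
23 | diene diol: C9–CH=CH2 (C11=C12), 2α,6α-diol, 4β-CH2OTBDPS | CC1=C(C=C)[C@@]2(C)C[C@@H](O)C[C@](C)(CO[Si](c3ccccc3)(c3ccccc3)C(C)(C)C)[C@@H]2[C@@H](O)C1 | intermediate
24 | 4-bromofuran-2(5H)-one | O=C1C=C(Br)CO1 | starting material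
25 | B-(C12-alkyl)-9-BBN adduct of 23 (hydroxyls drawn free) | CC1=C(CCB2C3CCCC2CCC3)[C@@]2(C)C[C@@H](O)C[C@](C)(CO[Si](c3ccccc3)(c3ccccc3)C(C)(C)C)[C@@H]2[C@@H](O)C1 | intermediate
26 | 19-O-TBDPS ether of the target | CC1=C(CCC2=CC(=O)OC2)[C@@]2(C)C[C@@H](O)C[C@](C)(CO[Si](c3ccccc3)(c3ccccc3)C(C)(C)C)[C@@H]2[C@@H](O)C1 | intermediate
27 | 2α,6α,19-trihydroxylabda-8,13-dien-15,16-olide | CC1=C(CCC2=CC(=O)OC2)[C@@]2(C)C[C@@H](O)C[C@](C)(CO)[C@@H]2[C@@H](O)C1 | target

**Count and risks**

Total step count: 17. Longest linear sequence: 17 steps (from 1).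

Steps most likely to fail:

1. Step 11 (intramolecular Diels–Alder). The ester tether may fail to reach the folded reactive conformer, because of syn-pseudoaxial strain between the 2α-ester and the 4α-methyl and the need for the less favoured ester rotamer. A [1,5]-hydrogen shift of the diene or polymerisation could then outrun cycloaddition. Fallback, setting out from 15 and coming back at 19: dienol 15 is inverted by a Mitsunobu reaction with benzoic acid (PPh3, DIAD) to the 2α-benzoate diene F1. F1 is combined intermolecularly with but-2-ynal (Me2AlCl, CH2Cl2, −40 °C). Addition should occur on the α-face, because with the 2α-benzoate equatorial the 4β-CH2OTBDPS group is pseudoaxial over the β-face. The formyl-bearing carbon should bond to C10 by the ortho rule, giving the ring-B diene aldehyde F2. iBu2AlH then reduces the aldehyde and cleaves the benzoate in one operation to give diol 19.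

2. Step 4 (C–H acetoxylation). Cyclopalladation may stall because of A1,3 strain around the O-acetyl oxime, or be steered to the C10 methyl through the minor oxime isomer. Fallback, setting out from 4 and coming back at 13: hydroxy ketone 4 is silylated (TESCl, imidazole) to the TES ether F3, converted (KN(SiMe3)2, PhNTf2) to the gem-dimethyl enol triflate F4, and desilylated (PPTS, MeOH) to the hydroxy enol triflate F5. Nitrosation (NOCl, pyridine) gives the nitrite ester F6. Barton nitrite photolysis (hν, benzene; then 2-propanol, reflux) moves the oxidation by 1,5-hydrogen transfer to the only methyl that is 1,3-syn to the 2β-oxygen, the 4β-methyl, giving the C19 aldoxime F7. Transoximation with aqueous glyoxylic acid gives the hydroxy aldehyde F8 (expected largely as its 2,19-lactol). NaBH4 reduces it to the diol triflate F9, and TBDPSCl followed by TESCl as in step 6 gives enol triflate 13.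

3. Step 10 (Mitsunobu with the alkynoic acid). Conjugate addition of PPh3 to the ynoate, or elimination at the hindered carbinol in place of substitution, may consume the material. Fallback, setting out from 15 and coming back at 17: dienol 15 undergoes the Mitsunobu reaction with 4-nitrobenzoic acid to the inverted 2α-(4-nitrobenzoate) diene F10. Methanolysis (K2CO3, MeOH) gives the 2α-dienol F11, which is acylated with retention by 2-butynoic acid 16 (DCC, DMAP cat., CH2Cl2, 0 °C) to give ester 17.

**Further compounds**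

F1 | step 11 | 2α-benzoate diene (4β-CH2OTBDPS) | C=CC1=C(C)C[C@@H](OC(=O)c2ccccc2)C[C@]1(C)CO[Si](c1ccccc1)(c1ccccc1)C(C)(C)C
F2 | step 11 | ring-B 5,8-diene C11 aldehyde with 2α-benzoate (10β-Me, 4β-CH2OTBDPS) | CC1=C(C=O)[C@@]2(C)C[C@@H](OC(=O)c3ccccc3)C[C@](C)(CO[Si](c3ccccc3)(c3ccccc3)C(C)(C)C)C2=CC1
F3 | step 4 | TES ether of 4 | O=C1[C@H](C)C[C@H](O[Si](CC)(CC)CC)CC1(C)C
F4 | step 4 | gem-dimethyl enol triflate, 2β-OTES | O=S(=O)(OC1=C(C)C[C@H](O[Si](CC)(CC)CC)CC1(C)C)C(F)(F)F
F5 | step 4 | gem-dimethyl enol triflate, 2β-OH | O=S(=O)(OC1=C(C)C[C@H](O)CC1(C)C)C(F)(F)F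
F6 | step 4 | 2β-nitrite ester of F5 | O=S(=O)(OC1=C(C)C[C@H](ON=O)CC1(C)C)C(F)(F)F
F7 | step 4 | C19 aldoxime (4β-CH=NOH, 2β-OH) enol triflate | O=S(=O)(OC1=C(C)C[C@H](O)C[C@]1(C)C=NO)C(F)(F)F
F8 | step 4 | C19 aldehyde (4β-CHO, 2β-OH) enol triflate, drawn in the open form | O=S(=O)(OC1=C(C)C[C@H](O)C[C@]1(C)C=O)C(F)(F)F
F9 | step 4 | diol enol triflate (4β-CH2OH, 2β-OH) | O=S(=O)(OC1=C(C)C[C@H](O)C[C@]1(C)CO)C(F)(F)F
F10 | step 10 | 2α-(4-nitrobenzoate) diene (4β-CH2OTBDPS) | C=CC1=C(C)C[C@@H](OC(=O)c2ccc(cc2)[N+](=O)[O-])C[C@]1(C)CO[Si](c1ccccc1)(c1ccccc1)C(C)(C)C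
F11 | step 10 | 2α-dienol (4β-CH2OTBDPS) | C=CC1=C(C)C[C@@H](O)C[C@]1(C)CO[Si](c1ccccc1)(c1ccccc1)C(C)(C)C
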